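## Structural features

Plakortolide Q (21) is a bicyclic peroxy lactone. A 1,2-dioxane, with the O–O bridge between C3 and C6, is cis-fused across C3–C4 to a γ-butyrolactone (C1–C4, ring oxygen on C4). C4 carries a methyl group. C6 carries a methyl group and the C7–C16 chain: six methylene groups (C7–C12), a (13E,15E)-diene and a terminal phenyl ring. The three stereocentres are (3R,4R,6S). C3 and C4 are adjacent and form the ring fusion; C6 is fully substituted and is separated from C4 by the C5 methylene and from C3 by the peroxide bridge. The fragile groups are the O–O bond (hydrogenation, low-valent metals, radicals, trivalent phosphorus), the C2 and C3 hydrogens (base can expel the C3 peroxy oxygen from the lactone enolate or start a Kornblum–DeLaMare fragmentation) and the styryl diene (diimide, singlet oxygen, strong acid). The real difficulty is to form both peroxide C–O bonds at stereogenic carbons, one of them quaternary, with C6 defined relative to the C3/C4 pair. The key step uses the fact that C2 (on C3), C7 (on C6) and the lactone oxygen (on C4) all lie on the same face of the dioxane. An ester oxygen between C1 and C7 can therefore tie a C3 hydroperoxide to a C6 ketone, fix C6 during ring closure, and then close the lactone at C4.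

## Logic of the disconnections

**21 ⇒ 18 + 19 (through 20).** The C13=C14 bond is cut. The diene would not survive diimide, so it is introduced last; 19 brings C14–C16, the phenyl ring and the C15=C16 geometry. The gain is a saturated chain ending in an aldehyde. The forward step must be E-selective and must expose the lactone to 20 only briefly and cold, because the C2 hydrogens are β to a peroxy leaving group.

**18 ⇒ 17 ⇒ 16.** No skeletal bond is cut; C13 is taken back to a silyl-protected alcohol. A silyl ether is the form of C13–O that tolerates ylide chemistry. Oxidation and desilylation must be run without base.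

**16 ⇒ 15 ⇒ 10 + 13 (through 14).** The C7–C8 bond is cut, by way of the C7=C8 double bond of 15. C7 is the carbon the key step releases as a primary alcohol, and its aldehyde 10 sits on a quaternary carbon and cannot enolise. C8–C13 come from one six-carbon piece, so the whole chain leaves the core. The ylide 14 must add faster than it deprotonates C2 or attacks O–O, and the reduction of 15 must spare the peroxide, which calls for diimide.

**10 ⇒ 9.** Only the oxidation level of C7 changes; the oxidant must leave O–O alone.

**9 ⇒ 5 (through 8, 7 and 6).** Three bonds are cut: C4–O of the lactone, C5–C6, and C6–O of the peroxide. The C1–O–C7 ester is reconnected, so that 5 is acyclic with C3 as its only stereocentre. The gain is two rings and two fully substituted stereocentres. The forward step must generate a peroxycarbenium ion inside an eight-membered ring, under dilution, faster than the allylic hydroperoxide decomposes, and the ester carbonyl must capture the C4 cation.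

**5 ⇒ 4 ⇒ 3.** The C3–O bond is cut in the sense of an ene reaction: the hydroperoxide and the C4=C5 double bond go back to the C3=C4 double bond of 3. The precursor becomes achiral. The forward step needs hydrogen abstraction from a C4 methyl group and not from C2, and then selection of one enantiomer of 4.

**3 ⇒ 1 + 2.** The ester O–C7 bond is cut; both pieces are commercial. The esterification must not move the β,γ-double bond into conjugation.

**13 ⇒ 12 ⇒ 11.** The C–P and O–Si bonds are cut, leading to a commercial bromo alcohol; the silyl ether must survive phosphonium salt formation.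

## Other disconnections considered

**Alternative 1:** The cut is the C4=C5 bond of the 3,6-dihydro-1,2-dioxine ester A2. The forward step is ring-closing metathesis of the acyclic peroxide A1 (isopropenyl on C3, vinyl on C6) with the second-generation Grubbs catalyst.
- In favour: the O–O bond is a spectator that ruthenium carbenes tolerate, a six-membered closure is easy, and the C7–C13 chain is already present, so no ylide or diimide chemistry is needed on a peroxide.
- Against: C3 and C6 must both be set beforehand on an acyclic, unsymmetrical peroxide with a tertiary allylic C–O bond. The plausible assembly (conjugate addition of a tertiary allylic hydroperoxide to a dienoate) gives no control at C3.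
- Against: the metathesis must form a trisubstituted olefin next to a quaternary carbon.
- Against: A2 still lacks the C4–O bond and the C4 stereocentre. Iodolactonisation would leave a C5 iodide whose removal goes through a radical β to the peroxide. Acid-mediated lactonisation passes through the same C4 cation as the chosen plan.
- Comparison: on precedent for the ring-closing event and on the number of steps after the key step (three or four against six) the alternative is the better. On structure it makes one ring and no stereocentre, against two rings and two stereocentres. On mechanism it is more reliable at the key step but moves the cationic or radical problem to the lactonisation. Total step count should be about equal, since A1 needs its own stereocontrolled preparation.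

**Alternative 2:** The cut removes the lactone carbons (O–C1 and C2–C3), leading to the 3-methoxy-1,2-dioxan-4-ol A3 and (trimethylsilyl)ketene A4. Forward, the tertiary C4 hydroxyl adds to A4 to give the (trimethylsilyl)acetate A5. Me3SiOTf then ionises the C3 methoxy group to a peroxycarbenium ion and turns the α-silyl ester into its silyl ketene acetal, whose carbon closes onto C3 to give the lactone A6, which has the structure of 16.
- In favour: addition of silyl ketene acetals to peroxycarbenium ions is a known reaction type. Delivery from the C4 oxygen can only give the cis ring fusion, so C4 sets C3. The ketene acylates hindered tertiary alcohols without base. Only steps 10 to 12 would remain.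
- Against: the step sets one stereocentre and presupposes C4 and C6 in the right relative configuration on a preformed dioxane with a labile peroxyacetal; the core problem is moved upstream, not solved.
- Against: the acyloxy group next to the C3 cation can participate through its carbonyl oxygen (a 1,3-dioxolan-2-ylium ion) and compete with C–C bond formation.
- Comparison: both plans rely on a peroxycarbenium ion; the alternative traps it with a strong π-nucleophile in a known manner, so on mechanistic precedent it is the better. On structure it gives one ring and one stereocentre against two and two. On step economy it is better after the key step and worse before it, because A3 needs a stereocontrolled dioxane synthesis about as long as the chosen route up to 9.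

**Alternative 3:** The cut is the C6–O bond of the dioxane. In the acyclic hydroperoxy acetal A7 (a 2-methyloxirane at C6/C7, a triethylsilyl ether at C4), acid (camphorsulfonic acid or Yb(OTf)3) activates the epoxide. The hydroperoxy oxygen attacks the tertiary carbon C6 with inversion (6-exo) to give the 1,2-dioxane A8 as both C3 epimers, with C7–OH free.
- In favour: opening of epoxides by hydroperoxides is a known way to 1,2-dioxanes. The step is stereospecific, so C6 is as secure as the epoxide. Electronic preference (tertiary carbon) and ring-size preference (six over seven) agree.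
- Against: C4 and C6 must be made independently beforehand, and enantiopure 2,2-disubstituted terminal epoxides are not easy to obtain.
- Against: cationic character at C6 can erode the inversion or cause rearrangement, and the acid can remove the triethylsilyl group.
- Against: A8 still lacks C1–C2 and the C3 stereocentre, so a lactone annulation of the kind in alternative 2 must follow, and then the same six-step chain extension from C7–OH.
- Comparison: on mechanism the alternative is the better (known reaction type, no cation–olefin cascade). On control of C6 it is the equal of the chosen plan (stereospecific opening against tether control). On structure and step economy it is weaker: one ring per key step, one stereocentre transferred, and a longest linear sequence clearly above ten steps.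

Key step: step 4

Assumption: horseradish peroxidase is taken to reduce the (S)-enantiomer of 4 faster, so that 5 is the hydroperoxide left over; this sense of discrimination cannot be predicted for an aliphatic allylic hydroperoxide, and the configuration of 5 has to be confirmed before step 4.

## Route

Step 1
Reactants: 1 4-methylpent-3-enoic acid; 2 chloroacetone
Product: 3 2-oxopropyl 4-methylpent-3-enoate
Conditions: KHCO3, NaI (cat.), DMF, rt
Reagents that add atoms: none
Why: Carboxylate O-alkylation (SN2) by an α-chloro ketone with iodide catalysis; bicarbonate is too weak a base to move the β,γ-double bond into conjugation.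

Step 2
Reactants: 3 2-oxopropyl 4-methylpent-3-enoate
Product: 4 2-oxopropyl 3-hydroperoxy-4-methylpent-4-enoate (racemic)
Conditions: O2, visible light, 5,10,15,20-tetraphenylporphyrin (cat.), CH2Cl2, 0 °C
Reagents that add atoms: oxygen, O=O
Why: Schenck ene reaction: singlet oxygen bonds to C3, a hydrogen is taken from a C4 methyl group and the double bond moves to C4=C5. Abstraction at the geminal-dimethyl end is favoured and the C2 hydrogens next to the ester carbonyl are poor donors, so the β-hydroperoxy ester should predominate; C3 is formed racemic.

Step 3
Reactants: 4 2-oxopropyl 3-hydroperoxy-4-methylpent-4-enoate (racemic)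
Product: 5 2-oxopropyl (3R)-3-hydroperoxy-4-methylpent-4-enoate
Conditions: horseradish peroxidase (cat.), guaiacol, KH2PO4/K2HPO4 buffer (pH 6), 20 °C, stopped just past half conversion
Reagents that add atoms: none
Why: Peroxidase-catalysed kinetic resolution, a known behaviour of ene-derived secondary allylic hydroperoxides: one enantiomer is reduced to the alcohol with guaiacol as electron donor. The C3 centre of 5 is selected, not formed, and the alcohol is removed by chromatography.

Step 4
Reactants: 5 2-oxopropyl (3R)-3-hydroperoxy-4-methylpent-4-enoate
Product: 9 (3R,4R,6R)-3,6-epidioxy-7-hydroxy-4,6-dimethylheptano-1,4-lactone, via cyclic peroxyhemiketal 6 (not isolated), via peroxycarbenium ion 7 (not isolated), via tricyclic alkoxyoxolanylium ion 8 (not isolated)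
Conditions: BF3·OEt2 (0.3 equiv), CH2Cl2 (0.005 M), −78 → −20 °C; then H2O, 0 °C
Reagents that add atoms: water, O
Why: Proposed new method: BF3 promotes addition of the C3 hydroperoxide to the tethered ketone (eight-membered peroxyhemiketal 6) and ionisation to the peroxycarbenium ion 7; the closest known reaction types are Lewis-acid cyclisations of unsaturated peroxyketals through peroxycarbenium ions and Prins cyclisations terminated by a carboxyl oxygen, joined here and run through a medium-ring tether. The dioxane closes by attack of the isopropenyl terminus C5 on C6 (6-endo-trig cation–olefin closure, tertiary cation at C4); because the C1–O–C7 bridge spans C3 and C6, the transition state is a boat-like bicyclo[4.2.2] array and cannot be a chair. The lactone closes by attack of the ester carbonyl oxygen on the C4 cation (five-membered, 5-exo-type closure) to give the 2-alkoxyoxolan-2-ylium ion 8, a cyclic dialkoxycarbenium ion and not a 1,3-dioxolan-2-ylium ion. Water adds at C1 of 8 and the hemiorthoester collapses to the γ-lactone, releasing the C7 hydroxyl and the proton, so the acid turns over and the step is a net isomerisation. C6 is controlled by the tether: C7 can only be bonded on the face of the new ring that carries C2, so (3R) enforces (6R) in 9. C4 is controlled by the same ester: its carbonyl oxygen reaches the cation only from the C2 face, which gives the cis ring fusion and (4R). The step needs cyclisation to beat intermolecular peroxyketalisation, Hock cleavage of the allylic hydroperoxide and acyl transfer from the activated ester to the OOH group; high dilution, low temperature and sub-stoichiometric acid are chosen for this, and the irreversible C–C bond formation should drain the unfavourable peroxyhemiketal equilibrium.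

Step 5
Reactants: 9 (3R,4R,6R)-3,6-epidioxy-7-hydroxy-4,6-dimethylheptano-1,4-lactone
Product: 10 (3R,4R,6R)-3,6-epidioxy-4,6-dimethyl-7-oxoheptano-1,4-lactone
Conditions: Dess–Martin periodinane, CH2Cl2, 0 °C → rt
Reagents that add atoms: none
Why: Dess–Martin oxidation of a primary alcohol; C6 bears no hydrogen, so the α-peroxy aldehyde cannot epimerise or fragment by the Kornblum–DeLaMare path, and the O–O bond is inert to the hypervalent iodine reagent.

Step 6
Reactants: 11 6-bromohexan-1-ol
Product: 12 (6-bromohexyloxy)(tert-butyl)dimethylsilane
Conditions: TBSCl, imidazole, CH2Cl2, rt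
Reagents that add atoms: tert-butyldimethylsilyl chloride, CC(C)(C)[Si](C)(C)Cl
Why: Imidazole-promoted silylation of a primary alcohol; the silyl ether masks C13–O through the ylide and diimide steps.

Step 7
Reactants: 12 (6-bromohexyloxy)(tert-butyl)dimethylsilane
Product: 13 [6-(tert-butyldimethylsilyloxy)hexyl]triphenylphosphonium bromide
Conditions: PPh3, MeCN, 80 °C
Reagents that add atoms: triphenylphosphine, c1ccc(cc1)P(c1ccccc1)c1ccccc1
Why: SN2 quaternisation of triphenylphosphine by a primary bromide under neutral conditions, which the silyl ether tolerates.

Step 8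
Reactants: 10 (3R,4R,6R)-3,6-epidioxy-4,6-dimethyl-7-oxoheptano-1,4-lactone; 13 [6-(tert-butyldimethylsilyloxy)hexyl]triphenylphosphonium bromide
Product: 15 (3R,4R,6R,7Z)-13-(tert-butyldimethylsilyloxy)-3,6-epidioxy-4,6-dimethyltridec-7-eno-1,4-lactone, via phosphonium ylide 14 (not isolated)
Conditions: 13 (1.3 equiv), NaN(SiMe3)2 (1.2 equiv), THF, −78 → 0 °C; then 10, −78 → −20 °C
Reagents that add atoms: none
Why: Wittig olefination with a non-stabilised ylide: the salt is in slight excess over the base so that no free amide meets the lactone, and addition to the unenolisable α-oxygenated aldehyde at −78 °C should be faster than proton abstraction at C2 or attack on O–O. The Z geometry is of no consequence because the double bond is reduced next.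

Step 9
Reactants: 15 (3R,4R,6R,7Z)-13-(tert-butyldimethylsilyloxy)-3,6-epidioxy-4,6-dimethyltridec-7-eno-1,4-lactone
Product: 16 (3R,4R,6S)-13-(tert-butyldimethylsilyloxy)-3,6-epidioxy-4,6-dimethyltridecano-1,4-lactone
Conditions: KO2CN=NCO2K, AcOH, MeOH/CH2Cl2, 0 °C → rt
Reagents that add atoms: none
Why: Diimide reduction: HN=NH, formed by protonation and decarboxylation of the azodicarboxylate, transfers two hydrogens to C7=C8 in a concerted syn manner and leaves O–O, C=O and the silyl ether untouched, whereas catalytic hydrogenation would cleave the peroxide. The C6 descriptor changes from R to S only because the ranking of its substituents changes.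

Step 10
Reactants: 16 (3R,4R,6S)-13-(tert-butyldimethylsilyloxy)-3,6-epidioxy-4,6-dimethyltridecano-1,4-lactone
Product: 17 (3R,4R,6S)-3,6-epidioxy-13-hydroxy-4,6-dimethyltridecano-1,4-lactone
Conditions: HF·pyridine, THF/pyridine, 0 °C → rt
Reagents that add atoms: none
Why: Fluoride-induced cleavage of the primary silyl ether under buffered acidic conditions; basic Bu4NF is avoided because of the base-sensitive β-peroxy lactone.

Step 11
Reactants: 17 (3R,4R,6S)-3,6-epidioxy-13-hydroxy-4,6-dimethyltridecano-1,4-lactone
Product: 18 (3R,4R,6S)-3,6-epidioxy-4,6-dimethyl-13-oxotridecano-1,4-lactone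
Conditions: Dess–Martin periodinane, CH2Cl2, 0 °C → rt
Reagents that add atoms: none
Why: Dess–Martin oxidation of the remote primary alcohol under neutral to weakly acidic conditions that leave the peroxide and the lactone alone.

Step 12
Reactants: 18 (3R,4R,6S)-3,6-epidioxy-4,6-dimethyl-13-oxotridecano-1,4-lactone; 19 diethyl [(2E)-3-phenylprop-2-en-1-yl]phosphonate (diethyl cinnamylphosphonate)
Product: 21 plakortolide Q [(3R,4R,6S,13E,15E)-3,6-epidioxy-4,6-dimethyl-16-phenylhexadeca-13,15-dieno-1,4-lactone], via sodium phosphonate carbanion 20 (not isolated)
Conditions: 19 (1.3 equiv), NaN(SiMe3)2 (1.2 equiv), THF, −78 °C; then 18, −78 → 0 °C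
Reagents that add atoms: none
Why: Horner–Wadsworth–Emmons olefination: the allylic phosphonate carbanion adds reversibly to the aldehyde and eliminates through the anti adduct to the (13E) alkene, while the (15E) geometry comes in with 19. Base is limiting relative to 19 and the temperature is low, to spare the C2 hydrogens.

## Compound list

1 | 4-methylpent-3-enoic acid | CC(C)=CCC(=O)O | starting material
2 | chloroacetone (1-chloropropan-2-one) | CC(=O)CCl | starting material
3 | 2-oxopropyl 4-methylpent-3-enoate | CC(C)=CCC(=O)OCC(C)=O | intermediate
4 | 2-oxopropyl 3-hydroperoxy-4-methylpent-4-enoate (racemic) | C=C(C)C(CC(=O)OCC(C)=O)OO | intermediate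
5 | 2-oxopropyl (3R)-3-hydroperoxy-4-methylpent-4-enoate | C=C(C)[C@@H](CC(=O)OCC(C)=O)OO | intermediate
6 | (8R)-3-hydroxy-3-methyl-8-(prop-1-en-2-yl)-1,2,5-trioxocan-6-one, cyclic peroxyhemiketal, both configurations at the hemiketal carbon | C=C(C)[C@H]1CC(=O)OCC(C)(O)OO1 | intermediate (not isolated)
7 | peroxycarbenium ion derived from 6 by loss of hydroxide at C6 (eight-membered ring, cationic centre at C6, drawn as the oxonium form) | C=C(C)[C@H]1CC(=O)OCC(C)=[O+]O1 | intermediate (not isolated)
8 | tricyclic 2-alkoxyoxolan-2-ylium ion (C1 bonded to C2, to the oxygen on C4 and to the oxygen on C7; 3,6-peroxide bridge in place; 3R,4R,6R) | C[C@]1(CO3)C[C@@]2(C)[O+]=C3C[C@H]2OO1 | intermediate (not isolated)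
9 | (3R,4R,6R)-3,6-epidioxy-7-hydroxy-4,6-dimethylheptano-1,4-lactone [(3R,4aR,7aR)-3-(hydroxymethyl)-3,4a-dimethyltetrahydro-3H-furo[3,2-c][1,2]dioxin-6(4H)-one] | C[C@]1(CO)C[C@@]2(C)OC(=O)C[C@H]2OO1 | intermediate
10 | (3R,4R,6R)-3,6-epidioxy-4,6-dimethyl-7-oxoheptano-1,4-lactone | C[C@]1(C=O)C[C@@]2(C)OC(=O)C[C@H]2OO1 | intermediate
11 | 6-bromohexan-1-ol | OCCCCCCBr | starting material
12 | (6-bromohexyloxy)(tert-butyl)dimethylsilane | BrCCCCCCO[Si](C)(C)C(C)(C)C | intermediate
13 | [6-(tert-butyldimethylsilyloxy)hexyl]triphenylphosphonium bromide | CC(C)(C)[Si](C)(C)OCCCCCC[P+](c1ccccc1)(c1ccccc1)c1ccccc1.[Br-] | intermediate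
14 | [6-(tert-butyldimethylsilyloxy)hexylidene]triphenylphosphorane | CC(C)(C)[Si](C)(C)OCCCCCC=P(c1ccccc1)(c1ccccc1)c1ccccc1 | intermediate (not isolated)
15 | (3R,4R,6R,7Z)-13-(tert-butyldimethylsilyloxy)-3,6-epidioxy-4,6-dimethyltridec-7-eno-1,4-lactone | C[C@]1(/C=C\CCCCCO[Si](C)(C)C(C)(C)C)C[C@@]2(C)OC(=O)C[C@H]2OO1 | intermediate
16 | (3R,4R,6S)-13-(tert-butyldimethylsilyloxy)-3,6-epidioxy-4,6-dimethyltridecano-1,4-lactone | C[C@]1(CCCCCCCO[Si](C)(C)C(C)(C)C)C[C@@]2(C)OC(=O)C[C@H]2OO1 | intermediate
17 | (3R,4R,6S)-3,6-epidioxy-13-hydroxy-4,6-dimethyltridecano-1,4-lactone | C[C@]1(CCCCCCCO)C[C@@]2(C)OC(=O)C[C@H]2OO1 | intermediate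
18 | (3R,4R,6S)-3,6-epidioxy-4,6-dimethyl-13-oxotridecano-1,4-lactone | C[C@]1(CCCCCCC=O)C[C@@]2(C)OC(=O)C[C@H]2OO1 | intermediate
19 | diethyl [(2E)-3-phenylprop-2-en-1-yl]phosphonate | CCOP(=O)(C/C=C/c1ccccc1)OCC | starting material
20 | sodium salt of the α-carbanion of 19 | [Na+].CCOP(=O)([CH-]/C=C/c1ccccc1)OCC | intermediate (not isolated)
21 | plakortolide Q, (3R,4R,6S,13E,15E)-3,6-epidioxy-4,6-dimethyl-16-phenylhexadeca-13,15-dieno-1,4-lactone [(3S,4aR,7aR)-3,4a-dimethyl-3-[(7E,9E)-10-phenyldeca-7,9-dien-1-yl]tetrahydro-3H-furo[3,2-c][1,2]dioxin-6(4H)-one] | C[C@]1(CCCCCC/C=C/C=C/c2ccccc2)C[C@@]2(C)OC(=O)C[C@H]2OO1 | target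

## Step count and least certain steps

Total: 12 steps. Longest linear sequence: 10 steps (steps 1–5 and 8–12, from 1 to 21); steps 6 and 7 form the side branch.

**Step 4 (key step, proposed new method).** The most likely failure is that the eight-membered peroxyhemiketal does not close at a useful rate. Intermolecular peroxyketalisation, acid-induced Hock cleavage of the allylic hydroperoxide or acyl transfer from the activated ester to the hydroperoxide would then take over. The causes are the entropic and transannular cost of the medium ring and the destabilisation of the C6 cation by the neighbouring acyloxymethyl group. The fallback uses known reaction types and gives up the tether; it sets out from 5 and returns at 9. Commercial 1-(tert-butyldimethylsilyloxy)propan-2-one is converted with HC(OMe)3, MeOH and pyridinium tosylate into 1-(tert-butyldimethylsilyloxy)-2,2-dimethoxypropane F1. Ketal exchange of 5 with F1 (pyridinium tosylate, CH2Cl2) should give the mixed peroxyketal 2-oxopropyl (3R)-3-{[1-(tert-butyldimethylsilyloxy)-2-methoxypropan-2-yl]peroxy}-4-methylpent-4-enoate F2. Me3SiOTf in CH2Cl2 at −78 °C ionises the methoxy group; the acyclic peroxycarbenium ion closes onto the isopropenyl group through a chair-like transition state, the ester carbonyl captures the C4 cation, and the acetonyl group is lost on aqueous work-up. Without the tether C6 is not controlled, so (3R,4R,6R)-7-(tert-butyldimethylsilyloxy)-3,6-epidioxy-4,6-dimethylheptano-1,4-lactone F3 is expected together with its C6 epimer, (3R,4R,6S)-7-(tert-butyldimethylsilyloxy)-3,6-epidioxy-4,6-dimethylheptano-1,4-lactone F4, and the two must be separated by chromatography. HF·pyridine then converts F3 into 9.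

**Step 3.** The most likely failure is insufficient discrimination between the enantiomers, or consumption of the wanted one, because the two carbon substituents at C3 (isopropenyl and the ester-bearing methylene) are similar in size. Slow hydrolysis of the activated ester in buffer is a second concern. The fallback replaces kinetic resolution by physical separation: preparative chromatography of 4 on a cellulose tris(3,5-dimethylphenylcarbamate) stationary phase, collecting the (R)-enantiomer. It sets out from 4 and returns at 5 and makes no new compound (entry F0).

**Step 8.** The most likely failure is proton abstraction at C2 by the strongly basic ylide, followed by β-elimination that opens the dioxane, or attack of the nucleophilic phosphorus ylide on the O–O bond; both compete because the aldehyde is neopentyl-like and hindered. The fallback is a phosphorus-free Julia–Kocienski olefination; it sets out from 12 and 10 and returns at 16. 12 is converted with 1-phenyl-1H-tetrazole-5-thiol and K2CO3 into 5-{[6-(tert-butyldimethylsilyloxy)hexyl]sulfanyl}-1-phenyl-1H-tetrazole F5, which H2O2 and (NH4)6Mo7O24 oxidise to 5-{[6-(tert-butyldimethylsilyloxy)hexyl]sulfonyl}-1-phenyl-1H-tetrazole F6. F6 is deprotonated with KN(SiMe3)2 in THF at −78 °C and 10 is added. This should give mainly (3R,4R,6R,7E)-13-(tert-butyldimethylsilyloxy)-3,6-epidioxy-4,6-dimethyltridec-7-eno-1,4-lactone F7, possibly mixed with 15; both are reduced by diimide as in step 9 to 16.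

**Step 12.** The most likely failure is deprotonation at C2 by the phosphonate carbanion, with expulsion of the C3 peroxy oxygen, or incomplete E selectivity at C13=C14; the carbanion 20 is about as basic as the lactone enolate. The fallback uses a far less basic semi-stabilised ylide and corrects the geometry afterwards; it sets out from 18 and returns at 21. Commercial cinnamyltriphenylphosphonium chloride is deprotonated with one equivalent of NaN(SiMe3)2 to triphenyl[(2E)-3-phenylprop-2-en-1-ylidene]phosphorane F8, which should convert 18 at −78 → 0 °C into 21 mixed with its 13Z isomer, (3R,4R,6S,13Z,15E)-3,6-epidioxy-4,6-dimethyl-16-phenylhexadeca-13,15-dieno-1,4-lactone F9. Catalytic I2 in daylight then equilibrates F9 to the more stable (13E,15E)-diene 21.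

## Further compounds

F1 | step 4 | 1-(tert-butyldimethylsilyloxy)-2,2-dimethoxypropane | COC(C)(CO[Si](C)(C)C(C)(C)C)OC
F2 | step 4 | 2-oxopropyl (3R)-3-{[1-(tert-butyldimethylsilyloxy)-2-methoxypropan-2-yl]peroxy}-4-methylpent-4-enoate (both configurations at the ketal carbon) | C=C(C)[C@@H](CC(=O)OCC(C)=O)OOC(C)(OC)CO[Si](C)(C)C(C)(C)C
F3 | step 4 | (3R,4R,6R)-7-(tert-butyldimethylsilyloxy)-3,6-epidioxy-4,6-dimethylheptano-1,4-lactone | C[C@]1(CO[Si](C)(C)C(C)(C)C)C[C@@]2(C)OC(=O)C[C@H]2OO1
F4 | step 4 | (3R,4R,6S)-7-(tert-butyldimethylsilyloxy)-3,6-epidioxy-4,6-dimethylheptano-1,4-lactone | C[C@@]1(CO[Si](C)(C)C(C)(C)C)C[C@@]2(C)OC(=O)C[C@H]2OO1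
F0 | step 3 | none | none
F5 | step 8 | 5-{[6-(tert-butyldimethylsilyloxy)hexyl]sulfanyl}-1-phenyl-1H-tetrazole | CC(C)(C)[Si](C)(C)OCCCCCCSc1nnnn1-c1ccccc1
F6 | step 8 | 5-{[6-(tert-butyldimethylsilyloxy)hexyl]sulfonyl}-1-phenyl-1H-tetrazole | CC(C)(C)[Si](C)(C)OCCCCCCS(=O)(=O)c1nnnn1-c1ccccc1
F7 | step 8 | (3R,4R,6R,7E)-13-(tert-butyldimethylsilyloxy)-3,6-epidioxy-4,6-dimethyltridec-7-eno-1,4-lactone | C[C@]1(/C=C/CCCCCO[Si](C)(C)C(C)(C)C)C[C@@]2(C)OC(=O)C[C@H]2OO1
F8 | step 12 | triphenyl[(2E)-3-phenylprop-2-en-1-ylidene]phosphorane | c1ccccc1/C=C/C=P(c1ccccc1)(c1ccccc1)c1ccccc1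
F9 | step 12 | (3R,4R,6S,13Z,15E)-3,6-epidioxy-4,6-dimethyl-16-phenylhexadeca-13,15-dieno-1,4-lactone | C[C@]1(CCCCCC/C=C\C=C\c2ccccc2)C[C@@]2(C)OC(=O)C[C@H]2OO1
A1 | alternative 1 | methyl (3R)-3-({(3S)-10-[(tert-butyldimethylsilyl)oxy]-3-methyldec-1-en-3-yl}peroxy)-4-methylpent-4-enoate | C[C@@](C=C)(CCCCCCCO[Si](C)(C)C(C)(C)C)OO[C@H](CC(=O)OC)C(C)=C
A2 | alternative 1 | methyl 2-[(3R,6S)-6-{7-[(tert-butyldimethylsilyl)oxy]heptyl}-4,6-dimethyl-3,6-dihydro-1,2-dioxin-3-yl]acetate | C[C@]1(CCCCCCCO[Si](C)(C)C(C)(C)C)C=C(C)[C@@H](CC(=O)OC)OO1
A3 | alternative 2 | (4R,6S)-6-{7-[(tert-butyldimethylsilyl)oxy]heptyl}-3-methoxy-4,6-dimethyl-1,2-dioxan-4-ol (both C3 epimers) | C[C@]1(CCCCCCCO[Si](C)(C)C(C)(C)C)C[C@@](C)(O)C(OC)OO1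
A4 | alternative 2 | (trimethylsilyl)ketene | C[Si](C)(C)C=C=O
A5 | alternative 2 | (4R,6S)-6-{7-[(tert-butyldimethylsilyl)oxy]heptyl}-3-methoxy-4,6-dimethyl-1,2-dioxan-4-yl 2-(trimethylsilyl)acetate (both C3 epimers) | C[C@]1(CCCCCCCO[Si](C)(C)C(C)(C)C)C[C@@](C)(OC(=O)C[Si](C)(C)C)C(OC)OO1
A6 | alternative 2 | (3R,4R,6S)-13-(tert-butyldimethylsilyloxy)-3,6-epidioxy-4,6-dimethyltridecano-1,4-lactone | C[C@]1(CCCCCCCO[Si](C)(C)C(C)(C)C)C[C@@]2(C)OC(=O)C[C@H]2OO1
A7 | alternative 3 | triethyl{[(2R)-1-hydroperoxy-1-methoxy-2-methyl-3-[(2S)-2-methyloxiran-2-yl]propan-2-yl]oxy}silane (both C1 epimers) | C[C@]1(C[C@@](C)(O[Si](CC)(CC)CC)C(OC)OO)CO1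
A8 | alternative 3 | [(3R,5R)-6-methoxy-3,5-dimethyl-5-(triethylsilyloxy)-1,2-dioxan-3-yl]methanol (both C6 epimers) | C[C@]1(CO)C[C@@](C)(O[Si](CC)(CC)CC)C(OC)OO1
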